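## Analysis of the target

The target is a 3,8-linked biflavanone. Unit 1 is a 5,7-dihydroxyflavanone with a catechol ring on C2, and its C3 is bonded to C8 of unit 2, a 5,7-dihydroxyflavanone with a 4-hydroxyphenyl group on C2. There are three stereocentres: C2 and C3 of unit 1 are both R, which places the catechol ring and the unit 2 aryl group cis on ring C, and C2 of unit 2 is S. The unit 2 centre lies beyond the aryl–C3 bond, so it cannot be set by relay from unit 1. The cis pair is the less stable arrangement, and C3–H is both benzylic and α to the C4 ketone, so acid or base met after that ketone exists can drain it to the trans isomer. Both rings C open to chalcones under base, which would scramble the C2 centres, and the seven free phenols are prone to oxidation. The C3–C8 bond joins an sp3 carbon to an arene with two ortho oxygens and is too crowded to be made comfortably by coupling. The route rests on one feature: once unit 1 has a C3=C4 double bond, O1–C2 is an allylic and benzylic aryl ether, so ring C can be closed at O1–C2 by a phenoxide on an allyl–palladium complex, and the C2 aryl group of the resulting 2H-chromene can then control C3.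

## Retrosynthetic reasoning

**24 to 23.** The last cut removes seven O-benzyl groups. Benzyl is inert to every reagent used earlier and leaves by neutral hydrogenolysis, which is the gentlest way to expose a cis-2,3-flavanone that tolerates neither acid nor base.

**23 to 22.** Both C4 ketones are traced back to carbinols. The unit 1 ketone should appear only one step from the end, so that C3 is not enolisable while the skeleton is assembled. The unit 2 carbinol is in 22 only because the hydroborating agent also reduces that ketone; one oxidation restores both.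

**22 to 20.** C4–O and C3–H of unit 1 are cut back to the C3=C4 alkene of a 2-aryl-2H-chromene. Syn addition of H and B from the face away from the C2 aryl group puts hydrogen on C3 on that face, so the unit 2 aryl group ends up cis to the catechol ring. This turns a thermodynamically uphill relationship into a kinetically controlled one.

**20 to 18 and 19.** The C2–aryl bond of unit 2 is cut. Until then unit 2 is carried as a chromone, which is flat, has no stereocentre to lose, and gives only reversible ring opening with amines. Catalyst-controlled conjugate arylation with 19 then sets the remote centre independently of unit 1. It comes after the ring closure because a flavanone would not survive the condensation and organometallic steps, and before the hydroboration because the chromone would not survive that.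

**18 to 17 (key disconnection).** O1–C2 of unit 1 is cut, opening ring C to a phenol and an allylic carbonate. This is the one bond of ring C whose formation creates C2 while leaving the alkene needed to control C3. The carbinol centre of 17 can be racemic, since it becomes planar in the allyl complex. The forward step has to ionise the carbonate, reach a geometry that can close, and form the C–O bond under ligand control. 17 is drawn with ring A trans to the carbinol carbon: the condensation below delivers that geometry, and it keeps the free phenol from reaching the carbinol carbon without the metal.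

**17 to 16 to 15, and 15 to 11 and 14.** The phenol is kept silylated until just before the key step so that the carbonate can be put on the carbinol alone. The carbinol C–aryl bond is cut to the enal 11 and the arylzinc reagent 14, made from 12. An organozinc adds to the aldehyde and leaves the chromone untouched.

**11 to 7 and 10.** The C3=C4 double bond of the future unit 1 is cut by an aldol condensation between the arylacetaldehyde 7 and the aldehyde 10. The crowded inter-unit bond then never has to be made by coupling, because the carbon that becomes C3 is already attached to C8 of unit 2 in 7.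

**7 to 6 to 4 to 3 to 2 to 1.** The aldehyde comes from cleavage of an allyl group. The C8–CH2 bond is cut by a Claisen transform (3 to 4), which can deliver the allyl group only to the one free ortho position. The chromone ring comes from the acetyl group of 4 and one extra carbon, through 5.

**10 to 9 to 8.** The ring A aldehyde is the dibenzyl ether of 8, with the third, chelated phenol silylated.

## Alternatives that were turned down

**Alternative 1:** Ring A of unit 1 would be made last, by cutting C4a–C5 and C8–C8a. The dihydropyranone A2 already holds O1, C2, C3 and C4 with both aryl groups cis and a phenylsulfinyl group on the future C4a. The bis(silyloxy)diene A3 would add across its C5=C6 bond, and the adduct would aromatise by losing the sulfinyl and methoxy groups to give the 5,7-dihydroxychromanone A1.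
- For it: such polarised cycloadditions are regiochemically dependable, and the two new phenols emerge free and therefore distinct from the benzyl ethers. Unit 1 also arrives at the ketone oxidation level, so no hydroboration and reoxidation are needed; on that count it is stronger than the chosen route.
- Against it: the whole stereochemical problem of unit 1 is moved into A2. A2 is a cis-2,3-diaryl vinylogous ester whose C3–H is α to a carbonyl and whose ring can open by retro-oxa-Michael reaction. It would have to be made as one enantiomer and one diastereomer, then survive heating with a basic, nucleophilic diene and the elimination that follows. The chromone of unit 2 is a second electron-poor alkene open to A3, and C2 of unit 2 is still unset in A1.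
- Comparison: the chosen route gives up direct arrival at the ketone. In return it creates the labile cis pair two steps from the end, by an addition with a clear steric bias, and needs no enantiopure precursor.

**Alternative 2:** Ring C of unit 1 would grow out of a four-membered ring, by cutting O1–C8a and C4–C4a. Fluoride would release the aryne from the silyl triflate A6, and the aryne would insert between the carbonyl carbon and the ring oxygen of the cis-β-lactone A5. A5 carries the catechol ring on C4 and the complete benzylated unit 2 on C3. The product A4 is identical with 23.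
- For it: this is the most convergent plan. One step leads from A5 to the last intermediate, both centres of unit 1 are carried over untouched, and the ketone is in place. In steps after the key step it clearly beats the chosen route.
- Against it: the ring oxygen of a β-lactone is a poor nucleophile towards an aryne. Insertion would have to outrun two easy decay paths of A5 under basic fluoride. One is loss of the C3 proton, which is benzylic and α to the carbonyl, leading to the trans lactone or ring opening. The other is ionisation of the C4–O bond next to the electron-rich catechol ring, followed by decarboxylation. The oxygen also has to attack the aryne carbon remote from the benzyloxy group, which is expected but not enforced. A5 itself, an enantiopure cis-3,4-diaryl-β-lactone with a base-sensitive flavanone attached, is at least as hard to make as the cis pair of the target.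
- Comparison: the chosen route is longer at the end, but each centre is set by a reaction of known stereochemical course, and the intermediate that carries the risk (17) is made from simple aldehydes with no stereocontrol at all.

**Alternative 3:** Ring A of unit 2 would be built onto a finished chromene, by cutting C8–C8a, C6–C7 and C4a–C8a of unit 2. On heating, the cyclobutenone A9 would open to a vinylketene. Cycloaddition with the alkyne of the silyl ynol ether A8, opening of the new four-membered ring and six-electron closure would leave the resorcinol monosilyl ether A7 (Danheiser benzannulation).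
- For it: the crowded C3–C8 bond begins as an unhindered alkyne–alkene bond and the arene is grown around it. The three oxygens of the new ring come out differently protected (free, silyl, benzyl), which is more than the chosen route offers. On the hindered bond the two plans are equal in intent, since the chosen route also avoids a coupling.
- Against it: the annulation needs prolonged heating, and a 2-aryl-2H-chromene opens reversibly to an ortho-quinone methide under such conditions, which would erode C2. A8 presupposes that C2 has already been set by some other asymmetric step and that a sensitive ynol ether can be built on the chromene. A7 is also far from the target: ring C of unit 2 (C-acylation between two oxygens, then an enantioselective closure) and the whole end-game on unit 1 would still follow.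
- Comparison: the chosen route reaches the chromene stage with unit 2 already present as a chromone, and sets C2 in the same operation that closes ring C.

Key step: step 12

**Remarks on the chemistry (assumptions).**
- (a) Step 8 is taken to give the (E)-enal 11 (ring A trans to the formyl group), and 15–17 keep that geometry. The key step does not depend on it, because the allyl complex has to pass through a syn/anti shift in any case.
- (b) The hand of the chiral ligand in step 12 is chosen so that (S)-18 is formed, and that in step 13 is the expected one; each is to be confirmed on a first run, for step 13 with 6 as a model chromone.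
- (c) C2 of the chromene ring is S in 18 and 20 and R in 22–24, and C3 is S in 22 and R in 23–24, with no change of spatial arrangement. Only the CIP priorities change, with the hybridisation of C3 and the oxidation level of C4.

## Route

Step 1
Reactants: 1 2,4,6-trihydroxyacetophenone
Product: 2 1-[2,4-bis(benzyloxy)-6-hydroxyphenyl]ethanone
Conditions: BnBr (2.1 equiv), K2CO3, DMF, rt
Reagents that add atoms: benzyl bromide, BrCc1ccccc1
Why: Williamson etherification; the hydroxyl hydrogen-bonded to the acetyl group is the least nucleophilic and should stay free when two equivalents of halide are used.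

Step 2
Reactants: 2 1-[2,4-bis(benzyloxy)-6-hydroxyphenyl]ethanone
Product: 3 1-[2-(allyloxy)-4,6-bis(benzyloxy)phenyl]ethanone
Conditions: allyl bromide, K2CO3, DMF, 60 °C
Reagents that add atoms: allyl bromide, C=CCBr
Why: Williamson etherification of the chelated phenol, which needs only mild heating with a reactive allylic halide.

Step 3
Reactants: 3 1-[2-(allyloxy)-4,6-bis(benzyloxy)phenyl]ethanone
Product: 4 1-[3-allyl-4,6-bis(benzyloxy)-2-hydroxyphenyl]ethanone
Conditions: PhNEt2, 195 °C
Reagents that add atoms: none
Why: Aromatic Claisen rearrangement; one ortho position carries the acetyl group, so the allyl group can migrate only to the free ortho carbon, the future C8 of unit 2, and tautomerisation restores the chelated phenol.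

Step 4
Reactants: 4 1-[3-allyl-4,6-bis(benzyloxy)-2-hydroxyphenyl]ethanone
Product: 6 8-allyl-5,7-bis(benzyloxy)-4H-chromen-4-one, via enaminone 5 (not isolated)
Conditions: Me2NCH(OMe)2, toluene, 100 °C; then HCl (aq.), CH2Cl2, rt
Reagents that add atoms: N,N-dimethylformamide dimethyl acetal, COC(OC)N(C)C
Why: Condensation of the methyl ketone with the amide acetal gives the enaminone; under acid the ortho phenol adds in conjugate fashion and dimethylamine leaves, which closes the 2,3-unsubstituted chromone.

Step 5
Reactants: 6 8-allyl-5,7-bis(benzyloxy)-4H-chromen-4-one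
Product: 7 [5,7-bis(benzyloxy)-4-oxo-4H-chromen-8-yl]acetaldehyde
Conditions: OsO4 (2 mol%), NaIO4 (3 equiv), 2,6-lutidine, dioxane/H2O, rt
Reagents that add atoms: osmium tetroxide, O=[Os](=O)(=O)=O; sodium periodate, [Na+].[O-]I(=O)(=O)=O
Why: Lemieux–Johnson cleavage; OsO4 should dihydroxylate the terminal alkene far faster than the electron-poor chromone C2=C3 bond, and periodate cleaves the diol; ozone would be less discriminating towards the chromone and the alkoxyarenes. The aldehyde is used at once.

Step 6
Reactants: 8 2,4,6-trihydroxybenzaldehyde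
Product: 9 2,4-bis(benzyloxy)-6-hydroxybenzaldehyde
Conditions: BnBr (2.0 equiv), K2CO3, DMF, 0 °C to rt
Reagents that add atoms: benzyl bromide, BrCc1ccccc1
Why: Williamson etherification with the same selectivity as in step 1; the hydroxyl chelated to the formyl group should remain.

Step 7
Reactants: 9 2,4-bis(benzyloxy)-6-hydroxybenzaldehyde
Product: 10 2,4-bis(benzyloxy)-6-[(triisopropylsilyl)oxy]benzaldehyde
Conditions: TIPSOTf, 2,6-lutidine, CH2Cl2, 0 °C
Reagents that add atoms: triisopropylsilyl trifluoromethanesulfonate, CC(C)[Si](OS(=O)(=O)C(F)(F)F)(C(C)C)C(C)C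
Why: Silylation of the chelated phenol with a reactive silyl triflate; the triisopropylsilyl ether should survive amine catalysis, the organozinc and acylation, and still leave with buffered fluoride.

Step 8
Reactants: 7 [5,7-bis(benzyloxy)-4-oxo-4H-chromen-8-yl]acetaldehyde; 10 2,4-bis(benzyloxy)-6-[(triisopropylsilyl)oxy]benzaldehyde
Product: 11 (2E)-3-{2,4-bis(benzyloxy)-6-[(triisopropylsilyl)oxy]phenyl}-2-[5,7-bis(benzyloxy)-4-oxo-4H-chromen-8-yl]prop-2-enal
Conditions: pyrrolidine (30 mol%), PhCO2H (30 mol%), 4 Å MS, toluene, 40 °C, slow addition of 7 to 10 (1.5 equiv); then wash with 1 M HCl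
Reagents that add atoms: none
Why: Amine-catalysed cross-aldol condensation: the enamine of 7 adds to the iminium ion of the non-enolisable aldehyde 10 and the amine is then eliminated; the conjugated (E)-enal with the two aryl groups cis is the expected thermodynamic product. Any chromone opened reversibly by the amine is an enaminone of the type of 5 and should re-close in the acid wash.

Step 9
Reactants: 11 (2E)-3-{2,4-bis(benzyloxy)-6-[(triisopropylsilyl)oxy]phenyl}-2-[5,7-bis(benzyloxy)-4-oxo-4H-chromen-8-yl]prop-2-enal; 12 4-bromo-1,2-bis(benzyloxy)benzene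
Product: 15 racemic (2E)-1-[3,4-bis(benzyloxy)phenyl]-3-{2,4-bis(benzyloxy)-6-[(triisopropylsilyl)oxy]phenyl}-2-[5,7-bis(benzyloxy)-4-oxo-4H-chromen-8-yl]prop-2-en-1-ol, via arylmagnesium bromide 13 (not isolated), via arylzinc chloride 14 (not isolated)
Conditions: 12, Mg, THF, 40 °C; ZnCl2 (1.0 equiv), 0 °C; then 11, THF, 0 °C to rt; aq. NH4Cl
Reagents that add atoms: none
Why: 1,2-Addition of an arylzinc halide, activated by the magnesium salt from the transmetalation; organozincs add to aldehydes but should leave the chromone carbonyl and enone alone, and without copper no conjugate addition is expected. The carbinol centre is left racemic on purpose.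

Step 10
Reactants: 15 racemic (2E)-1-[3,4-bis(benzyloxy)phenyl]-3-{2,4-bis(benzyloxy)-6-[(triisopropylsilyl)oxy]phenyl}-2-[5,7-bis(benzyloxy)-4-oxo-4H-chromen-8-yl]prop-2-en-1-ol
Product: 16 racemic (2E)-1-[3,4-bis(benzyloxy)phenyl]-3-{2,4-bis(benzyloxy)-6-[(triisopropylsilyl)oxy]phenyl}-2-[5,7-bis(benzyloxy)-4-oxo-4H-chromen-8-yl]prop-2-enyl methyl carbonate
Conditions: ClCO2Me, pyridine, DMAP (cat.), CH2Cl2, 0 °C
Reagents that add atoms: methyl chloroformate, COC(=O)Cl
Why: Acylation of the secondary alcohol under nucleophilic catalysis; the phenol is silylated, so only the carbinol can react. The carbonate is ionisable and should be purified on base-washed silica.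

Step 11
Reactants: 16 racemic (2E)-1-[3,4-bis(benzyloxy)phenyl]-3-{2,4-bis(benzyloxy)-6-[(triisopropylsilyl)oxy]phenyl}-2-[5,7-bis(benzyloxy)-4-oxo-4H-chromen-8-yl]prop-2-enyl methyl carbonate
Product: 17 racemic (2E)-1-[3,4-bis(benzyloxy)phenyl]-3-[2,4-bis(benzyloxy)-6-hydroxyphenyl]-2-[5,7-bis(benzyloxy)-4-oxo-4H-chromen-8-yl]prop-2-enyl methyl carbonate
Conditions: TBAF, AcOH (1.2 equiv each), THF, 0 °C; neutral work-up, used directly
Reagents that add atoms: none
Why: Fluoride cleaves the aryl silyl ether selectively, and acetic acid protonates the phenoxide at once so that base-induced expulsion of the carbonate is avoided. The (E) geometry keeps the phenol away from the carbinol carbon, so 17 should be isolable.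

Step 12
Reactants: 17 racemic (2E)-1-[3,4-bis(benzyloxy)phenyl]-3-[2,4-bis(benzyloxy)-6-hydroxyphenyl]-2-[5,7-bis(benzyloxy)-4-oxo-4H-chromen-8-yl]prop-2-enyl methyl carbonate
Product: 18 (2S)-2-[3,4-bis(benzyloxy)phenyl]-5,7-bis(benzyloxy)-3-[5,7-bis(benzyloxy)-4-oxo-4H-chromen-8-yl]-2H-chromene
Conditions: Pd2(dba)3·CHCl3 (2.5 mol%), trans-N,N,2,2-tetramethyl-4,4,8,8-tetraphenyltetrahydro[1,3]dioxolo[4,5-e][1,3,2]dioxaphosphepin-6-amine (10 mol%) as a single enantiomer, whichever gives (S)-18, toluene, 0 °C to rt, dark, no added base
Reagents that add atoms: none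
Why: Zerovalent palladium carrying the phosphoramidite ionises the carbonate of 17 anti to the leaving group; the methyl carbonate ion loses CO2 and the methoxide so formed deprotonates the phenol, so base appears only after ionisation (Tsuji–Trost chemistry under neutral conditions). The first allyl complex has ring A syn, that is cis to the central chromonyl group, and cannot close; an η3–η1–η3 shift through the carbon bearing ring A brings ring A anti, a geometry that the central aryl group makes less costly than in an allyl with hydrogen on the middle carbon. The phenoxide then attacks the terminus bearing the catechol ring on the face away from the metal, which forms O1–C2 and closes ring C with all three allyl carbons inside the six-membered ring (6-endo with respect to the allyl unit); closure onto the terminus bearing ring A would have to make a benzoxete, so only one regiochemistry is open. The closest known reaction is the palladium/phosphoramidite-catalysed enantioselective cyclisation of (E)-ortho-hydroxycinnamyl esters to 2-aryl-2H-chromenes; the aryl group on the central allyl carbon goes beyond it. C2 is set by the ligand, which decides which enantioface of the catechol-bearing terminus is bound to palladium in the complex that closes. Because each terminus carries a single substituent, the η3–η1–η3 shifts exchange syn and anti positions but not the two faces of the allyl unit, so the two enantiomers of 17 converge only if the metal also changes face; that is possible here because the deprotonated intermediate is at the same time a zerovalent palladium complex of a planar ortho-quinone methide, and also by allyl exchange between palladium centres. The step therefore needs face exchange faster than ring closure, and closure on the metal faster than closure of metal-free quinone methide; the (E) geometry of 17, which excludes direct uncatalysed attack, the absence of added base and a nonpolar solvent at or below room temperature are chosen to secure both.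

Step 13
Reactants: 18 (2S)-2-[3,4-bis(benzyloxy)phenyl]-5,7-bis(benzyloxy)-3-[5,7-bis(benzyloxy)-4-oxo-4H-chromen-8-yl]-2H-chromene; 19 [4-(benzyloxy)phenyl]boronic acid
Product: 20 (2S)-5,7-bis(benzyloxy)-2-[4-(benzyloxy)phenyl]-8-{(2S)-5,7-bis(benzyloxy)-2-[3,4-bis(benzyloxy)phenyl]-2H-chromen-3-yl}-2,3-dihydro-4H-chromen-4-one
Conditions: 19 (2.5 equiv), Pd(OCOCF3)2 (10 mol%), (R)-4-tert-butyl-2-(pyridin-2-yl)-4,5-dihydrooxazole (12 mol%), NH4PF6 (30 mol%), H2O (5 equiv), ClCH2CH2Cl, 40 °C, dark
Reagents that add atoms: none
Why: Conjugate addition of an arylboronic acid to a chromone catalysed by cationic divalent palladium with a pyridine–oxazoline ligand (transmetalation, enantioselective insertion of the chromone C2=C3 bond, protonolysis of the palladium enolate); the ligand sets C2 of unit 2. The chromene alkene is trisubstituted and shielded and should not insert, and no base is present to open the new flavanone.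

Step 14
Reactants: 20 (2S)-5,7-bis(benzyloxy)-2-[4-(benzyloxy)phenyl]-8-{(2S)-5,7-bis(benzyloxy)-2-[3,4-bis(benzyloxy)phenyl]-2H-chromen-3-yl}-2,3-dihydro-4H-chromen-4-one
Product: 22 (2S)-5,7-bis(benzyloxy)-2-[4-(benzyloxy)phenyl]-8-{(2R,3S,4S)-5,7-bis(benzyloxy)-2-[3,4-bis(benzyloxy)phenyl]-4-hydroxy-3,4-dihydro-2H-chromen-3-yl}-3,4-dihydro-2H-chromen-4-ol (both epimers at the carbinol of unit 2), via borane adduct 21 (not isolated)
Conditions: BH3·THF (5 equiv), THF, 0 °C to rt; then NaOH (aq.), H2O2, 0 °C
Reagents that add atoms: hydrogen peroxide, OO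
Why: Hydroboration–oxidation; strain against the C3 aryl group pushes the C2 aryl group pseudo-axial, so B–H should add syn from the opposite face, with hydrogen to C3 and boron to the less substituted C4, which leaves the unit 2 aryl group cis to the catechol ring and the C4 hydroxyl trans to both after oxidation with retention. Borane also reduces the unit 2 ketone, which protects that ring from base during the oxidative work-up and is undone in step 15.

Step 15
Reactants: 22 (2S)-5,7-bis(benzyloxy)-2-[4-(benzyloxy)phenyl]-8-{(2R,3S,4S)-5,7-bis(benzyloxy)-2-[3,4-bis(benzyloxy)phenyl]-4-hydroxy-3,4-dihydro-2H-chromen-3-yl}-3,4-dihydro-2H-chromen-4-ol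
Product: 23 (2R,3R)-5,7-bis(benzyloxy)-2-[3,4-bis(benzyloxy)phenyl]-3-{(2S)-5,7-bis(benzyloxy)-2-[4-(benzyloxy)phenyl]-4-oxo-3,4-dihydro-2H-chromen-8-yl}-2,3-dihydro-4H-chromen-4-one
Conditions: Dess–Martin periodinane (3 equiv), NaHCO3, CH2Cl2, 0 °C to rt; chromatography on neutral silica
Reagents that add atoms: none
Why: Dess–Martin oxidation of both secondary benzylic alcohols under buffered conditions that do not enolise the product; C3 is not touched, so the cis arrangement should be kept as long as acid and base are avoided afterwards.

Step 16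
Reactants: 23 (2R,3R)-5,7-bis(benzyloxy)-2-[3,4-bis(benzyloxy)phenyl]-3-{(2S)-5,7-bis(benzyloxy)-2-[4-(benzyloxy)phenyl]-4-oxo-3,4-dihydro-2H-chromen-8-yl}-2,3-dihydro-4H-chromen-4-one
Product: 24 (2R,3R)-2-(3,4-dihydroxyphenyl)-3-[(2S)-5,7-dihydroxy-2-(4-hydroxyphenyl)-4-oxo-3,4-dihydro-2H-chromen-8-yl]-5,7-dihydroxy-2,3-dihydro-4H-chromen-4-one
Conditions: H2 (1 atm), 10% Pd/C, EtOAc/MeOH, rt, stopped at full conversion
Reagents that add atoms: none
Why: Hydrogenolysis of seven aryl benzyl ethers under neutral conditions; the aryl ketones, conjugated with electron-rich rings, are poor substrates for reduction at this pressure, and no acid or base is present to epimerise C3 or open either ring C.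

## Compound list

1 | 2,4,6-trihydroxyacetophenone | CC(=O)c1c(O)cc(O)cc1O | starting material
2 | 1-[2,4-bis(benzyloxy)-6-hydroxyphenyl]ethanone | CC(=O)c1c(O)cc(OCc2ccccc2)cc1OCc1ccccc1 | intermediate
3 | 1-[2-(allyloxy)-4,6-bis(benzyloxy)phenyl]ethanone | CC(=O)c1c(OCC=C)cc(OCc2ccccc2)cc1OCc1ccccc1 | intermediate
4 | 1-[3-allyl-4,6-bis(benzyloxy)-2-hydroxyphenyl]ethanone | CC(=O)c1c(O)c(CC=C)c(OCc2ccccc2)cc1OCc1ccccc1 | intermediate
5 | (2E)-1-[3-allyl-4,6-bis(benzyloxy)-2-hydroxyphenyl]-3-(dimethylamino)prop-2-en-1-one (not isolated) | CN(C)/C=C/C(=O)c1c(O)c(CC=C)c(OCc2ccccc2)cc1OCc1ccccc1 | intermediate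
6 | 8-allyl-5,7-bis(benzyloxy)-4H-chromen-4-one | C=CCc1c(OCc2ccccc2)cc(OCc2ccccc2)c2c(=O)ccoc12 | intermediate
7 | [5,7-bis(benzyloxy)-4-oxo-4H-chromen-8-yl]acetaldehyde | O=CCc1c(OCc2ccccc2)cc(OCc2ccccc2)c2c(=O)ccoc12 | intermediate
8 | 2,4,6-trihydroxybenzaldehyde | O=Cc1c(O)cc(O)cc1O | starting material
9 | 2,4-bis(benzyloxy)-6-hydroxybenzaldehyde | O=Cc1c(O)cc(OCc2ccccc2)cc1OCc1ccccc1 | intermediate
10 | 2,4-bis(benzyloxy)-6-[(triisopropylsilyl)oxy]benzaldehyde | O=Cc1c(O[Si](C(C)C)(C(C)C)C(C)C)cc(OCc2ccccc2)cc1OCc1ccccc1 | intermediate
11 | (2E)-3-{2,4-bis(benzyloxy)-6-[(triisopropylsilyl)oxy]phenyl}-2-[5,7-bis(benzyloxy)-4-oxo-4H-chromen-8-yl]prop-2-enal | O=C/C(=C/c1c(O[Si](C(C)C)(C(C)C)C(C)C)cc(OCc2ccccc2)cc1OCc1ccccc1)c1c(OCc2ccccc2)cc(OCc2ccccc2)c2c(=O)ccoc12 | intermediate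
12 | 4-bromo-1,2-bis(benzyloxy)benzene | Brc1ccc(OCc2ccccc2)c(OCc2ccccc2)c1 | starting material
13 | [3,4-bis(benzyloxy)phenyl]magnesium bromide (not isolated) | Br[Mg]c1ccc(OCc2ccccc2)c(OCc2ccccc2)c1 | intermediate
14 | [3,4-bis(benzyloxy)phenyl]zinc chloride (not isolated) | Cl[Zn]c1ccc(OCc2ccccc2)c(OCc2ccccc2)c1 | intermediate
15 | racemic (2E)-1-[3,4-bis(benzyloxy)phenyl]-3-{2,4-bis(benzyloxy)-6-[(triisopropylsilyl)oxy]phenyl}-2-[5,7-bis(benzyloxy)-4-oxo-4H-chromen-8-yl]prop-2-en-1-ol | OC(c1ccc(OCc2ccccc2)c(OCc2ccccc2)c1)/C(=C/c1c(O[Si](C(C)C)(C(C)C)C(C)C)cc(OCc2ccccc2)cc1OCc1ccccc1)c1c(OCc2ccccc2)cc(OCc2ccccc2)c2c(=O)ccoc12 | intermediate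
16 | racemic methyl carbonate of 15 | COC(=O)OC(c1ccc(OCc2ccccc2)c(OCc2ccccc2)c1)/C(=C/c1c(O[Si](C(C)C)(C(C)C)C(C)C)cc(OCc2ccccc2)cc1OCc1ccccc1)c1c(OCc2ccccc2)cc(OCc2ccccc2)c2c(=O)ccoc12 | intermediate
17 | racemic (2E)-1-[3,4-bis(benzyloxy)phenyl]-3-[2,4-bis(benzyloxy)-6-hydroxyphenyl]-2-[5,7-bis(benzyloxy)-4-oxo-4H-chromen-8-yl]prop-2-enyl methyl carbonate | COC(=O)OC(c1ccc(OCc2ccccc2)c(OCc2ccccc2)c1)/C(=C/c1c(O)cc(OCc2ccccc2)cc1OCc1ccccc1)c1c(OCc2ccccc2)cc(OCc2ccccc2)c2c(=O)ccoc12 | intermediate
18 | (2S)-2-[3,4-bis(benzyloxy)phenyl]-5,7-bis(benzyloxy)-3-[5,7-bis(benzyloxy)-4-oxo-4H-chromen-8-yl]-2H-chromene | O=c1ccoc2c1c(OCc1ccccc1)cc(OCc1ccccc1)c2C1=Cc2c(OCc3ccccc3)cc(OCc3ccccc3)cc2O[C@H]1c1ccc(OCc2ccccc2)c(OCc2ccccc2)c1 | intermediate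
19 | [4-(benzyloxy)phenyl]boronic acid | OB(O)c1ccc(OCc2ccccc2)cc1 | starting material
20 | (2S)-5,7-bis(benzyloxy)-2-[4-(benzyloxy)phenyl]-8-{(2S)-5,7-bis(benzyloxy)-2-[3,4-bis(benzyloxy)phenyl]-2H-chromen-3-yl}-2,3-dihydro-4H-chromen-4-one | O=C1C[C@@H](c2ccc(OCc3ccccc3)cc2)Oc2c1c(OCc1ccccc1)cc(OCc1ccccc1)c2C1=Cc2c(OCc3ccccc3)cc(OCc3ccccc3)cc2O[C@H]1c1ccc(OCc2ccccc2)c(OCc2ccccc2)c1 | intermediate
21 | borane adduct of 20, drawn as the C4 alkylborane of unit 1 and the alkoxyborane of the reduced unit 2 ketone (representative, not isolated) | [BH2]OC1C[C@@H](c2ccc(OCc3ccccc3)cc2)Oc2c1c(OCc1ccccc1)cc(OCc1ccccc1)c2[C@H]1[C@H]([BH2])c2c(OCc3ccccc3)cc(OCc3ccccc3)cc2O[C@H]1c1ccc(OCc2ccccc2)c(OCc2ccccc2)c1 | intermediate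
22 | (2S)-5,7-bis(benzyloxy)-2-[4-(benzyloxy)phenyl]-8-{(2R,3S,4S)-5,7-bis(benzyloxy)-2-[3,4-bis(benzyloxy)phenyl]-4-hydroxy-3,4-dihydro-2H-chromen-3-yl}-3,4-dihydro-2H-chromen-4-ol; unit 1 is 2,3-cis-3,4-trans, the carbinol of unit 2 is a mixture of epimers | OC1C[C@@H](c2ccc(OCc3ccccc3)cc2)Oc2c1c(OCc1ccccc1)cc(OCc1ccccc1)c2[C@H]1[C@H](O)c2c(OCc3ccccc3)cc(OCc3ccccc3)cc2O[C@H]1c1ccc(OCc2ccccc2)c(OCc2ccccc2)c1 | intermediate
23 | (2R,3R)-5,7-bis(benzyloxy)-2-[3,4-bis(benzyloxy)phenyl]-3-{(2S)-5,7-bis(benzyloxy)-2-[4-(benzyloxy)phenyl]-4-oxo-3,4-dihydro-2H-chromen-8-yl}-2,3-dihydro-4H-chromen-4-one | O=C1C[C@@H](c2ccc(OCc3ccccc3)cc2)Oc2c1c(OCc1ccccc1)cc(OCc1ccccc1)c2[C@H]1C(=O)c2c(OCc3ccccc3)cc(OCc3ccccc3)cc2O[C@H]1c1ccc(OCc2ccccc2)c(OCc2ccccc2)c1 | intermediate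
24 | (2R,3R)-2-(3,4-dihydroxyphenyl)-3-[(2S)-5,7-dihydroxy-2-(4-hydroxyphenyl)-4-oxo-3,4-dihydro-2H-chromen-8-yl]-5,7-dihydroxy-2,3-dihydro-4H-chromen-4-one | O=C1C[C@@H](c2ccc(O)cc2)Oc2c1c(O)cc(O)c2[C@H]1C(=O)c2c(O)cc(O)cc2O[C@H]1c1ccc(O)c(O)c1 | target

## Step count and weak points

Total: 16 steps. Longest linear sequence: 14 steps (steps 1–5 and 8–16, from 1). Steps 6 and 7 form the short branch.

**Step 12 (key step).** The most likely failure is loss of enantiocontrol. It can happen by ring closure of each enantiomer's allyl complex before the metal has changed face, a stereospecific course that returns racemic chromene from racemic carbonate. It can also happen by escape of the quinone methide from the metal, followed by ligand-free electrocyclisation. Slow ionisation is the second concern, because the di-ortho-substituted aryl group on the central allyl carbon stands across the allyl plane and crowds the metal. The fallback gives up asymmetric catalysis at this point. 17 is closed without a chiral ligand (Pd(PPh3)4 in THF, or K2CO3 in MeOH/THF, where the phenoxide expels the carbonate and the quinone methide closes) to the racemic 2H-chromene F1. The enantiomers are then separated by preparative HPLC on a cellulose- or amylose-carbamate chiral phase. The (2S) enantiomer is 18, where the route is rejoined, and the (2R) enantiomer F2 is set aside.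

**Step 8.** The most likely failure is self-condensation of the enolisable aldehyde 7 outrunning its addition to the hindered, electron-rich aldehyde 10, together with partial ring opening of the chromone by the amine. The fallback changes the order of bond formation, setting out from 7 and returning at 15:
- 14 is added to 7 to give the racemic alcohol F3.
- Dess–Martin oxidation gives the deoxybenzoin-type ketone F4, whose methylene is more acidic and whose carbonyl cannot self-condense.
- Knoevenagel-type condensation of F4 with 10 (piperidinium acetate, toluene, water removal) gives the (E)-α-aryl chalcone F5.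
- Luche reduction (NaBH4, CeCl3·7H2O, MeOH/THF, −40 °C) of F5 gives 15.

**Step 13.** Three processes threaten this step. Insertion may be slow because the chromone is electron-rich and crowded near O1 by the C8 substituent. Facial selectivity may be poor if the bias of the neighbouring chromene opposes the catalyst. The chromene C2 centre may erode by reversible ring opening under warm, weakly acidic conditions. The fallback drops catalyst control. 18 is arylated with an achiral catalyst at room temperature (Pd(OCOCF3)2 with 2,2'-bipyridine), which should give 20 together with its (2R) epimer at unit 2 F6. The two are diastereomers because unit 1 is already configured, so they can be separated by chromatography. F6 is recycled by equilibration at C2 of unit 2 with a mild base (NaOAc, EtOH, 50 °C) and separated again; the route is rejoined at 20.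

**Step 14.** The most likely failure is wrong regiochemistry. Boron at C3 is favoured electronically, because ring A stabilises positive charge at C4, and it would lead to elimination of the ring oxygen. Incomplete facial selectivity and protodeboronation of the electron-rich benzylic borane during oxidation are further risks. The fallback sets out from 20 and returns at 23, so step 15 is not needed:
- Dihydroxylation of 20 (OsO4, NMO, acetone/H2O) from the face away from the C2 aryl group gives the cis-3,4-diol F7.
- Dess–Martin oxidation of the secondary carbinol of F7 gives the 3-hydroxy-4-ketone F8.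
- SmI2 in THF/MeOH at −78 °C removes the tertiary hydroxyl through a samarium enolate. Protonation from the face away from the C2 aryl group should give the cis ketone 23.

**Step 16.** The most likely failures are over-reduction (hydrogenolysis of the benzylic C2–O bonds, reduction of the ketones) and epimerisation at C3 on the catalyst or during isolation of the heptaphenol. The fallback replaces hydrogenolysis by Lewis-acid debenzylation of 23 with BCl3 and pentamethylbenzene in CH2Cl2 at −78 °C, which leads directly to 24 without new intermediates.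

## Further compounds

F1 | step 12 | racemic 2-[3,4-bis(benzyloxy)phenyl]-5,7-bis(benzyloxy)-3-[5,7-bis(benzyloxy)-4-oxo-4H-chromen-8-yl]-2H-chromene | O=c1ccoc2c1c(OCc1ccccc1)cc(OCc1ccccc1)c2C1=Cc2c(OCc3ccccc3)cc(OCc3ccccc3)cc2OC1c1ccc(OCc2ccccc2)c(OCc2ccccc2)c1
F2 | step 12 | (2R)-2-[3,4-bis(benzyloxy)phenyl]-5,7-bis(benzyloxy)-3-[5,7-bis(benzyloxy)-4-oxo-4H-chromen-8-yl]-2H-chromene | O=c1ccoc2c1c(OCc1ccccc1)cc(OCc1ccccc1)c2C1=Cc2c(OCc3ccccc3)cc(OCc3ccccc3)cc2O[C@@H]1c1ccc(OCc2ccccc2)c(OCc2ccccc2)c1
F3 | step 8 | racemic 1-[3,4-bis(benzyloxy)phenyl]-2-[5,7-bis(benzyloxy)-4-oxo-4H-chromen-8-yl]ethanol | OC(Cc1c(OCc2ccccc2)cc(OCc2ccccc2)c2c(=O)ccoc12)c1ccc(OCc2ccccc2)c(OCc2ccccc2)c1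
F4 | step 8 | 1-[3,4-bis(benzyloxy)phenyl]-2-[5,7-bis(benzyloxy)-4-oxo-4H-chromen-8-yl]ethanone | O=C(Cc1c(OCc2ccccc2)cc(OCc2ccccc2)c2c(=O)ccoc12)c1ccc(OCc2ccccc2)c(OCc2ccccc2)c1
F5 | step 8 | (2E)-1-[3,4-bis(benzyloxy)phenyl]-3-{2,4-bis(benzyloxy)-6-[(triisopropylsilyl)oxy]phenyl}-2-[5,7-bis(benzyloxy)-4-oxo-4H-chromen-8-yl]prop-2-en-1-one | O=C(c1ccc(OCc2ccccc2)c(OCc2ccccc2)c1)/C(=C/c1c(O[Si](C(C)C)(C(C)C)C(C)C)cc(OCc2ccccc2)cc1OCc1ccccc1)c1c(OCc2ccccc2)cc(OCc2ccccc2)c2c(=O)ccoc12
F6 | step 13 | (2R)-5,7-bis(benzyloxy)-2-[4-(benzyloxy)phenyl]-8-{(2S)-5,7-bis(benzyloxy)-2-[3,4-bis(benzyloxy)phenyl]-2H-chromen-3-yl}-2,3-dihydro-4H-chromen-4-one | O=C1C[C@H](c2ccc(OCc3ccccc3)cc2)Oc2c1c(OCc1ccccc1)cc(OCc1ccccc1)c2C1=Cc2c(OCc3ccccc3)cc(OCc3ccccc3)cc2O[C@H]1c1ccc(OCc2ccccc2)c(OCc2ccccc2)c1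
F7 | step 14 | (2S)-5,7-bis(benzyloxy)-2-[4-(benzyloxy)phenyl]-8-{(2S,3R,4R)-5,7-bis(benzyloxy)-2-[3,4-bis(benzyloxy)phenyl]-3,4-dihydroxy-3,4-dihydro-2H-chromen-3-yl}-2,3-dihydro-4H-chromen-4-one (both hydroxyls trans to the C2 aryl group) | O=C1C[C@@H](c2ccc(OCc3ccccc3)cc2)Oc2c1c(OCc1ccccc1)cc(OCc1ccccc1)c2[C@@]1(O)[C@H](O)c2c(OCc3ccccc3)cc(OCc3ccccc3)cc2O[C@H]1c1ccc(OCc2ccccc2)c(OCc2ccccc2)c1
F8 | step 14 | (2S,3S)-5,7-bis(benzyloxy)-2-[3,4-bis(benzyloxy)phenyl]-3-{(2S)-5,7-bis(benzyloxy)-2-[4-(benzyloxy)phenyl]-4-oxo-3,4-dihydro-2H-chromen-8-yl}-3-hydroxy-2,3-dihydro-4H-chromen-4-one | O=C1C[C@@H](c2ccc(OCc3ccccc3)cc2)Oc2c1c(OCc1ccccc1)cc(OCc1ccccc1)c2[C@@]1(O)C(=O)c2c(OCc3ccccc3)cc(OCc3ccccc3)cc2O[C@H]1c1ccc(OCc2ccccc2)c(OCc2ccccc2)c1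
F0 | step 16 | none | none
A1 | alternative 1 | (2R,3R)-cis-2-[3,4-bis(benzyloxy)phenyl]-3-[5,7-bis(benzyloxy)-4-oxo-4H-chromen-8-yl]-5,7-dihydroxy-2,3-dihydro-4H-chromen-4-one | O=c1ccoc2c1c(OCc1ccccc1)cc(OCc1ccccc1)c2[C@H]1C(=O)c2c(O)cc(O)cc2O[C@H]1c1ccc(OCc2ccccc2)c(OCc2ccccc2)c1
A2 | alternative 1 | (2R,3R)-2-[3,4-bis(benzyloxy)phenyl]-3-[5,7-bis(benzyloxy)-4-oxo-4H-chromen-8-yl]-5-(phenylsulfinyl)-2,3-dihydro-4H-pyran-4-one (either configuration at sulfur) | O=c1ccoc2c1c(OCc1ccccc1)cc(OCc1ccccc1)c2[C@H]1C(=O)C(S(=O)c2ccccc2)=CO[C@H]1c1ccc(OCc2ccccc2)c(OCc2ccccc2)c1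
A3 | alternative 1 | 1-methoxy-1,3-bis(trimethylsilyloxy)buta-1,3-diene | COC(O[Si](C)(C)C)=CC(=C)O[Si](C)(C)C
A4 | alternative 2 | hepta-O-benzyl ether of the target, identical with 23 | O=C1C[C@@H](c2ccc(OCc3ccccc3)cc2)Oc2c1c(OCc1ccccc1)cc(OCc1ccccc1)c2[C@H]1C(=O)c2c(OCc3ccccc3)cc(OCc3ccccc3)cc2O[C@H]1c1ccc(OCc2ccccc2)c(OCc2ccccc2)c1
A5 | alternative 2 | (3R,4R)-cis-4-[3,4-bis(benzyloxy)phenyl]-3-{(2S)-5,7-bis(benzyloxy)-2-[4-(benzyloxy)phenyl]-4-oxo-3,4-dihydro-2H-chromen-8-yl}oxetan-2-one | O=C1C[C@@H](c2ccc(OCc3ccccc3)cc2)Oc2c1c(OCc1ccccc1)cc(OCc1ccccc1)c2[C@H]1C(=O)O[C@H]1c1ccc(OCc2ccccc2)c(OCc2ccccc2)c1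
A6 | alternative 2 | 3,5-bis(benzyloxy)-2-(trimethylsilyl)phenyl trifluoromethanesulfonate | C[Si](C)(C)c1c(OS(=O)(=O)C(F)(F)F)cc(OCc2ccccc2)cc1OCc1ccccc1
A7 | alternative 3 | (2S)-3-[4-(benzyloxy)-2-hydroxy-6-(triisopropylsilyloxy)phenyl]-2-[3,4-bis(benzyloxy)phenyl]-5,7-bis(benzyloxy)-2H-chromene | Oc1cc(OCc2ccccc2)cc(O[Si](C(C)C)(C(C)C)C(C)C)c1C1=Cc2c(OCc3ccccc3)cc(OCc3ccccc3)cc2O[C@H]1c1ccc(OCc2ccccc2)c(OCc2ccccc2)c1
A8 | alternative 3 | (2S)-2-[3,4-bis(benzyloxy)phenyl]-5,7-bis(benzyloxy)-3-{[(triisopropylsilyl)oxy]ethynyl}-2H-chromene | CC(C)[Si](OC#CC1=Cc2c(OCc3ccccc3)cc(OCc3ccccc3)cc2O[C@H]1c1ccc(OCc2ccccc2)c(OCc2ccccc2)c1)(C(C)C)C(C)C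
A9 | alternative 3 | 3-(benzyloxy)cyclobut-2-en-1-one | O=C1C=C(OCc2ccccc2)C1
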